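(Readings and results are calculated for substances that don't exist, noise included.)

Whatever vessel is used, the balance holds: substrate that has reacted stands as target or side product, apart from what the catalyst holds, and the catalyst charged amounts to 5.09% of the substrate charge. The meeting compared four ways of running the birch charge, and for each it wanted the share of target among target plus side product, the selectivity.

| setting | birch | ash | oak | elm | alpha | delta | theta | zeta |
|---|---|---|---|---|---|---|---|---|
| substrate | 0.055 M | 0.055 M | 0.055 M | 0.055 M | 0.055 M | 0.055 M (fed, over 15.0 h) | 0.055 M | 0.055 M |
| partner | 0.055 M | 0.028 M | 0.041 M | 0.055 M | 0.0550 M | 0.0550 M | 0.0550 M | 0.0550 M |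
| free catalyst | 2.8 mM | 2.8 mM | 2.8 mM | 4.2 mM | 2.8 mM | 2.8 mM | 2.8 mM | 2.8 mM |
| remark | run made earlier | run made earlier | run made earlier | run made earlier | plug flow through a tube for 30 h, no back-mixing | a stirred flask in which substrate is dosed at a steady rate over 15.0 h without added volume, worked up at 30 h | everything together in a closed stirred flask, run for 30 h | a single well-mixed tank run continuously and read at steady state, 30 h in it on average |
| time |  |  |  |  | 30 h | 30 h | 30 h |  |

| run | time / h | target / % | side product / % |
|---|---|---|---|
| birch | 4.00 | 16.8 | 1.2 |
| birch | 8.00 | 36.1 | 0.9 |
| birch | 12.0 | 50.9 | 3.0 |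
| birch | 15.0 | 58.4 | 5.6 |
| birch | 20.0 | 67.2 | 12.2 |
| birch | 25.0 | 70.7 | 15.6 |
| birch | 30.0 | 71.1 | 23.5 |
| ash | 1.33 | 5.3 | 2.0 |
| ash | 2.00 | 7.3 | 0 |
| ash | 3.00 | 10.7 | 0 |
| ash | 5.00 | 20.2 | 2.4 |
| ash | 8.00 | 28.0 | 1.2 |
| ash | 12.0 | 35.6 | 1.8 |
| ash | 20.0 | 46.4 | 3.0 |
| oak | 1.33 | 4.9 | 0.4 |
| oak | 2.00 | 9.9 | 1.0 |
| oak | 3.00 | 13.6 | 0 |
| oak | 5.00 | 21.5 | 0 |
| oak | 8.00 | 32.3 | 1.3 |
| oak | 12.0 | 45.4 | 1.3 |
| oak | 20.0 | 58.1 | 7.6 |
| elm | 4.00 | 29.0 | 1.3 |
| elm | 8.00 | 51.0 | 2.6 |
| elm | 10.0 | 58.6 | 3.0 |
| elm | 15.0 | 72.2 | 10.0 |
| elm | 20.0 | 76.2 | 16.4 |

(each reading ± 1 percentage point)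

* the set-up with the highest share of target in all that became target or side product, at the outlet or at the end ("none" if the first two lie within 2 percentage points) (alpha / delta / theta / zeta / none)
* share of target in all that became target or side product, at the outlet or at the end, alpha
* share of target in all that became target or side product, at the outlet or at the end, delta
* share of target in all that became target or side product, at the outlet or at the end, theta
* share of target in all that became target or side product, at the outlet or at the end, zeta

- the stated concentrations are those of everything mixed, before any reaction; amounts are the same in each set-up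
- the feed brings no volume worth counting
- the earlier runs were made in a closed, stirred flask

The kineticist opened. In birch the target builds first and the side product comes later, as if target were lost in a step second order in target. Between 15.0 h and 30.0 h she took the mean of the four target readings, squared it, and put at 0.0267 h⁻¹ the loss coefficient, the fraction of the charge turning to side product per hour per squared fraction of target.

At the last birch reading, she said, that means a loss of 0.0135 h⁻¹ of the charge, with the share reading 75.2%.

The process chemist turned this into a price for delay. With target held at its last birch reading, each hour at that loss by which a flask lags birch is reckoned to raise its share by 0.0107 h⁻¹, so clearing the margin is reckoned to take a lag of 1.86 h.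

My own reckoning, as keeper of the minutes, went further. The birch readings at 25.0 h left 13.7% of the charge neither target nor side product, and delta needs 2.05 h of dosing to have fed that much. Taking this as delta's lag, which is longer than the price, I put delta at 77.4%, which is 2.2 percentage points above the share read from birch.

The forecast differed. It gave alpha 75%, delta 76%, theta 75%, zeta 70% and best none, arguing “so substrate stays saturating and the path is nearly batch”.

The flasks gave delta 80.1%, which is 4.8 points above theta at 75.3%, so the best is delta.

    target + by-product → side product (k = 0.00740 M⁻¹ min⁻¹)
    partner + free catalyst → catalyst intermediate A (k = 1.80 M⁻¹ min⁻¹)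
    substrate + catalyst intermediate B → catalyst intermediate C (k = 2.00 M⁻¹ min⁻¹)
    catalyst intermediate A → by-product + catalyst intermediate B (k = 11.0 min⁻¹)
    catalyst intermediate C → free catalyst + target (k = 0.0260 min⁻¹)

Delta ended with 11.1% of its charge still substrate, beside 70.5% target and 17.5% side product. Alpha's side product stood at 23.0%, and at the loss carried from birch its difference from delta's equals a lag of 4.07 h, longer than the one I had assumed. In zeta, target stands at 52.7%, and the loss coefficient times its square times 30 h on average gives 22.2% of the charge as side product, while zeta's target and share put it at 21.5%.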